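The route rests on forming the C12–O and C13–O bonds last: the C12=C13–C14=O enone of the intact 14-membered ring is epoxidised by a peroxide anion. One operation closes the oxirane and sets C12 and C13. The step exploits that this 12E enone is the only reachable Michael acceptor, since the C1=C15 isopropylidene flank of C14 is tetrasubstituted and twisted, and that the macrocycle, stiffened by the C7–C10 oxolane with its Z C6=C7 enol ether, shows one face of C12=C13. The precursor is the macrocyclic dienone acetate 28, built as the single 12E isomer by alkenyl iodide–aldehyde ring closure (C13–C14) instead of as a double-bond isomer mixture.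

Key step: step 21

Assumption: atoms are numbered as in a cembrane (C1 bears the isopropylidene carbon C15, C4 the acetate, C14 is the ketone; TBS = tert-butyldimethylsilyl), and the antipodes named for the chiral reagents in step 5 and in the first fallback follow the usual empirical face rules, the SMILES strings being binding.

Step 1
Reactants: 1 diethyl 2-(propan-2-ylidene)propanedioate
Product: 2 2-(propan-2-ylidene)propane-1,3-diol
Conditions: DIBAL-H (4.5 equiv), CH2Cl2, −78 to 0 °C; Rochelle salt work-up
Reagents that add atoms: none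
Why: Hydride 1,2-reduction of both esters to the allylic diol should win over conjugate reduction because the β-carbon carries two methyl groups, so the tetrasubstituted C1=C15 alkene is in place from the start.

Step 2
Reactants: 2 2-(propan-2-ylidene)propane-1,3-diol
Product: 3 2-(TBSO-methyl)-3-methylbut-2-en-1-ol (mono-TBS ether of 2)
Conditions: NaH (1.0 equiv), THF, 0 °C; TBSCl (1.0 equiv), rt
Reagents that add atoms: tert-butyldimethylsilyl chloride, CC(C)(C)[Si](C)(C)Cl
Why: Monosilylation of a symmetric diol through its monosodium alkoxide differentiates C14 (silylated) from C2 (free) without a selectivity problem, since the two hydroxyls are equivalent.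

Step 3
Reactants: 3 2-(TBSO-methyl)-3-methylbut-2-en-1-ol
Product: 4 {[2-(bromomethyl)-3-methylbut-2-en-1-yl]oxy}(tert-butyl)dimethylsilane
Conditions: CBr4, PPh3, CH2Cl2, 0 °C
Reagents that add atoms: carbon tetrabromide, BrC(Br)(Br)Br
Why: Appel reaction, in which the primary allylic alcohol is replaced by bromide under neutral conditions that the silyl ether and the tetrasubstituted alkene tolerate.

Step 4
Reactants: 4 {[2-(bromomethyl)-3-methylbut-2-en-1-yl]oxy}(tert-butyl)dimethylsilane; 5 2-methylprop-2-en-1-ol
Product: 7 5-(TBSO-methyl)-6-methyl-2-methylidenehept-5-en-1-ol, via dilithiated 2-methylprop-2-en-1-ol 6 (not isolated)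
Conditions: 5, n-BuLi (2.2 equiv), TMEDA, Et2O–hexane, 0 °C to rt; then 4, THF, −78 °C to rt
Reagents that add atoms: none
Why: Allylic lithiation of the lithium alkoxide of 5 gives a C,O-dianion whose carbon terminus is alkylated by the primary allylic bromide (SN2, the SN2′ site being fully substituted), which forms C2–C3 and leaves an allylic alcohol for step 5.

Step 5
Reactants: 7 5-(TBSO-methyl)-6-methyl-2-methylidenehept-5-en-1-ol
Product: 8 {(2R)-2-[3-(TBSO-methyl)-4-methylpent-3-en-1-yl]oxiran-2-yl}methanol
Conditions: Ti(OiPr)4 (10 mol %), D-(−)-diisopropyl tartrate (12 mol %), t-BuOOH, 4 Å MS, CH2Cl2, −20 °C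
Reagents that add atoms: tert-butyl hydroperoxide, CC(C)(C)OO
Why: Sharpless asymmetric epoxidation of the 2-substituted allylic alcohol sets C4 under reagent control (the tartrate antipode that turns 5 itself into (R)-2-methylglycidol), and the other alkene, which has no free hydroxyl beside it, is not epoxidised.

Step 6
Reactants: 8 {(2R)-2-[3-(TBSO-methyl)-4-methylpent-3-en-1-yl]oxiran-2-yl}methanol
Product: 9 (2R)-5-(TBSO-methyl)-2,6-dimethylhept-5-ene-1,2-diol
Conditions: LiAlH4, THF, 0 °C
Reagents that add atoms: none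
Why: Hydride opens the epoxide at its unsubstituted CH2 carbon (SN2), which turns that carbon into the C4 methyl group and frees the tertiary alcohol without breaking a bond at C4, so the configuration is kept.

Step 7
Reactants: 9 (2R)-5-(TBSO-methyl)-2,6-dimethylhept-5-ene-1,2-diol
Product: 11 (2R)-2-[3-(TBSO-methyl)-4-methylpent-3-en-1-yl]-2-methyloxirane, via primary monotosylate 10 (not isolated)
Conditions: NaH (2.5 equiv), 1-(p-toluenesulfonyl)imidazole, THF, 0 °C to rt
Reagents that add atoms: none
Why: The primary hydroxyl is sulfonylated selectively and the tertiary alkoxide then closes the ring by intramolecular Williamson substitution (3-exo-tet), so the former CH2OH becomes the electrophilic C5 while C4 stays R.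

Step 8
Reactants: 12 methyl 4-oxobutanoate
Product: 14 (5R)-5-(prop-2-yn-1-yl)oxolan-2-one, via methyl (4R)-4-hydroxyhept-6-ynoate 13 (not isolated)
Conditions: allenylboronic acid pinacol ester, TRIP phosphoric acid (5 mol %, antipode giving 4R), 4 Å MS, toluene, −20 °C; then TsOH (cat.), CH2Cl2, rt
Reagents that add atoms: allenylboronic acid pinacol ester, C=C=CB1OC(C)(C)C(C)(C)O1
Why: Chiral-Brønsted-acid-catalysed propargylation of the aldehyde (SE2′ allenylboration through a closed six-membered transition state) sets C10 under catalyst control, and the γ-hydroxy ester lactonises on acid treatment.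

Step 9
Reactants: 14 (5R)-5-(prop-2-yn-1-yl)oxolan-2-one
Product: 16 (5R)-5-[(2E)-3-iodo-2-methylprop-2-en-1-yl]oxolan-2-one, via E-alkenyl(dimethyl)alane 15 (not isolated)
Conditions: AlMe3 (3 equiv), Cp2ZrCl2 (20 mol %), H2O (1 equiv), CH2Cl2, −30 °C; then I2, THF, −30 to 0 °C
Reagents that add atoms: trimethylaluminium, C[Al](C)C; iodine, II
Why: Zirconium-catalysed syn-carboalumination of the terminal alkyne (Negishi carboalumination, water-accelerated variant) places methyl on C12 and aluminium on C13, and iodinolysis with retention gives the 12E alkenyl iodide, the low temperature sparing the lactone.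

Step 10
Reactants: 16 (5R)-5-[(2E)-3-iodo-2-methylprop-2-en-1-yl]oxolan-2-one
Product: 17 (3S,5R)-5-[(2E)-3-iodo-2-methylprop-2-en-1-yl]-3-methyloxolan-2-one
Conditions: LDA, THF, −78 °C; MeI, −78 to −40 °C
Reagents that add atoms: iodomethane, CI
Why: Alkylation of the lactone enolate should occur anti to the C10 side chain on the ring envelope, so the 3,5-trans lactone with 8S is expected as the major isomer (substrate-controlled enolate alkylation).

Step 11
Reactants: 17 (3S,5R)-5-[(2E)-3-iodo-2-methylprop-2-en-1-yl]-3-methyloxolan-2-one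
Product: 18 (3S,5R)-5-[(2E)-3-iodo-2-methylprop-2-en-1-yl]-3-methyloxolan-2-ol (both anomers)
Conditions: DIBAL-H (1.1 equiv), CH2Cl2, −78 °C
Reagents that add atoms: none
Why: Partial reduction of the lactone stops at the lactol because the tetrahedral aluminium hemiacetal is stable at −78 °C.

Step 12
Reactants: 18 (3S,5R)-5-[(2E)-3-iodo-2-methylprop-2-en-1-yl]-3-methyloxolan-2-ol
Product: 19 (3S,5R,7E)-8-iodo-3,7-dimethyloct-7-en-1-yn-5-ol
Conditions: dimethyl (1-diazo-2-oxopropyl)phosphonate, K2CO3, MeOH, 0 °C to rt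
Reagents that add atoms: dimethyl (1-diazo-2-oxopropyl)phosphonate, COP(=O)(OC)C(=[N+]=[N-])C(C)=O
Why: Seyferth–Gilbert homologation in its Ohira–Bestmann form converts the open hydroxy aldehyde (in equilibrium with the lactol) into the terminal alkyne C6≡C7 and frees the C10 hydroxyl, the carbonate base being mild enough for C8 and the alkenyl iodide.

Step 13
Reactants: 19 (3S,5R,7E)-8-iodo-3,7-dimethyloct-7-en-1-yn-5-ol
Product: 20 tert-butyl{[(3S,5R,7E)-8-iodo-3,7-dimethyloct-7-en-1-yn-5-yl]oxy}dimethylsilane
Conditions: TBSCl, imidazole, DMF, rt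
Reagents that add atoms: tert-butyldimethylsilyl chloride, CC(C)(C)[Si](C)(C)Cl
Why: Silylation of the secondary alcohol leaves the alkyne C–H as the only acidic site for step 14 and keeps C10–O masked until C4–OH has been acetylated.

Step 14
Reactants: 20 tert-butyl{[(3S,5R,7E)-8-iodo-3,7-dimethyloct-7-en-1-yn-5-yl]oxy}dimethylsilane; 11 (2R)-2-[3-(TBSO-methyl)-4-methylpent-3-en-1-yl]-2-methyloxirane
Product: 22 (6R,10S,12R,14E)-15-iodo-2,6,10,14-tetramethyl-12-(TBSO)-3-(TBSO-methyl)pentadeca-2,14-dien-8-yn-6-ol, via lithium acetylide 21 (not isolated)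
Conditions: 20, MeLi (1.0 equiv), THF, −78 °C; BF3·OEt2; then 11, −78 °C
Reagents that add atoms: none
Why: Yamaguchi–Hirao alkynylation, in which the BF3-activated 2,2-disubstituted epoxide is opened by the alkynyl borate at its CH2 carbon (SN2), forming C5–C6 and releasing the C4 tertiary alcohol with C4 untouched, while methyllithium should deprotonate the alkyne much faster than it exchanges with the alkenyl iodide.

Step 15
Reactants: 22 (6R,10S,12R,14E)-15-iodo-2,6,10,14-tetramethyl-12-(TBSO)-3-(TBSO-methyl)pentadeca-2,14-dien-8-yn-6-ol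
Product: 23 (6R,10S,12R,14E)-15-iodo-2,6,10,14-tetramethyl-12-(TBSO)-3-(TBSO-methyl)pentadeca-2,14-dien-8-yn-6-yl acetate
Conditions: Ac2O, DMAP, Et3N, CH2Cl2, 40 °C
Reagents that add atoms: acetic anhydride, CC(=O)OC(C)=O
Why: DMAP-catalysed acylation puts the acetate on the only free hydroxyl, the hindered tertiary C4–OH, at a stage where no acid- or base-sensitive group is present.

Step 16
Reactants: 23 (6R,10S,12R,14E)-15-iodo-2,6,10,14-tetramethyl-12-(TBSO)-3-(TBSO-methyl)pentadeca-2,14-dien-8-yn-6-yl acetate
Product: 24 (6R,10S,12R,14E)-12-hydroxy-3-(hydroxymethyl)-15-iodo-2,6,10,14-tetramethylpentadeca-2,14-dien-8-yn-6-yl acetate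
Conditions: HF·pyridine, pyridine, THF, 0 °C to rt
Reagents that add atoms: none
Why: Fluoride-mediated desilylation removes both silyl ethers (C10 and C14) in one operation under buffered conditions that leave the tertiary acetate and the alkenyl iodide alone.

Step 17
Reactants: 24 (6R,10S,12R,14E)-12-hydroxy-3-(hydroxymethyl)-15-iodo-2,6,10,14-tetramethylpentadeca-2,14-dien-8-yn-6-yl acetate
Product: 25 (6R,10S,12R,14E)-3-formyl-12-hydroxy-15-iodo-2,6,10,14-tetramethylpentadeca-2,14-dien-8-yn-6-yl acetate
Conditions: MnO2, CH2Cl2, rt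
Reagents that add atoms: none
Why: Manganese dioxide oxidises only the allylic C14 alcohol, giving the α-isopropylidene aldehyde directly in conjugation, and leaves the saturated C10 carbinol untouched (chemoselective allylic oxidation).

Step 18
Reactants: 25 (6R,10S,12R,14E)-3-formyl-12-hydroxy-15-iodo-2,6,10,14-tetramethylpentadeca-2,14-dien-8-yn-6-yl acetate
Product: 26 (3R)-6-formyl-1-{(2Z,3S,5R)-5-[(2E)-3-iodo-2-methylprop-2-en-1-yl]-3-methyloxolan-2-ylidene}-3,7-dimethyloct-6-en-3-yl acetate
Conditions: Ph3PAuCl (2 mol %), AgOTf (2 mol %), 2,6-di-tert-butylpyridine (10 mol %), THF, 0 °C to rt; Et3N quench, Et3N-treated silica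
Reagents that add atoms: none
Why: Gold(I)-catalysed 5-exo-dig hydroalkoxylation, in which the C10 hydroxyl attacks C7 of the π-activated alkyne anti to gold and protodeauration with retention puts H6 trans to oxygen, so the oxolane closes with the Z C6=C7 enol ether, the hindered base suppressing acid-catalysed migration of the double bond into the ring.

Step 19
Reactants: 26 (3R)-6-formyl-1-{(2Z,3S,5R)-5-[(2E)-3-iodo-2-methylprop-2-en-1-yl]-3-methyloxolan-2-ylidene}-3,7-dimethyloct-6-en-3-yl acetate
Product: 27 (4R,6Z,8S,10R,12E)-14-hydroxy-7,10-epoxycembra-1(15),6,12-trien-4-yl acetate (both C14 epimers)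
Conditions: CrCl2 (10 equiv), NiCl2 (10 mol %), DMSO–THF, rt, 2 mM, slow addition
Reagents that add atoms: none
Why: Intramolecular Nozaki–Hiyama–Kishi reaction, in which nickel inserts into the alkenyl iodide with retention of the 12E geometry and the derived alkenylchromium(III) adds only to the aldehyde, closing the 14-membered ring at C13–C14, the uncontrolled C14 carbinol centre being removed in step 20.

Step 20
Reactants: 27 (4R,6Z,8S,10R,12E)-14-hydroxy-7,10-epoxycembra-1(15),6,12-trien-4-yl acetate
Product: 28 (4R,6Z,8S,10R,12E)-14-oxo-7,10-epoxycembra-1(15),6,12-trien-4-yl acetate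
Conditions: Dess–Martin periodinane, pyridine, CH2Cl2, 0 °C
Reagents that add atoms: none
Why: Dess–Martin oxidation of the doubly allylic alcohol gives the cross-conjugated dienone under buffered, non-aqueous conditions that should keep the enol ether and not isomerise the 12E double bond.

Step 21
Reactants: 28 (4R,6Z,8S,10R,12E)-14-oxo-7,10-epoxycembra-1(15),6,12-trien-4-yl acetate
Product: 29 (4R,6Z,8S,10R,12S,13R)-7,10:12,13-diepoxy-14-oxocembra-1(15),6-dien-4-yl acetate (CNP0162736.1)
Conditions: t-BuOOH (anhydrous, in decane), DBU, CH2Cl2, 0 °C to rt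
Reagents that add atoms: tert-butyl hydroperoxide, CC(C)(C)OO
Why: tert-Butylperoxide anion adds to C12, the β-carbon of the C12=C13–C14=O enone, and the C13 enolate then displaces tert-butoxide from the peroxide oxygen in a 3-exo-tet closure, so both C–O bonds of the oxirane form in one operation (Weitz–Scheffer nucleophilic epoxidation). The trans relationship of C11 and C14 on the oxirane follows from the 12E geometry of 28, and any rotation about C12–C13 in the enolate before closure leads to the same trans oxirane. The face is left to the substrate: C12=C13 sits on the rim of the macrocycle between the oxolane carbon C10 and the C14 carbonyl, and the peroxide should approach from the outer face of the conformer that keeps the C10–O bond away from the C12 methyl group, which would give 12S,13R. Chemoselectivity between the two enones on C14 is needed and is secured because the C1=C15 unit is tetrasubstituted, α-branched and twisted out of conjugation. The Z enol ether is electron-rich and should ignore a peroxide anion, and the tertiary acetate should not be cleaved by DBU in an aprotic medium.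

Compound list
1 | diethyl 2-(propan-2-ylidene)propanedioate | CCOC(=O)C(=C(C)C)C(=O)OCC | starting material
2 | 2-(propan-2-ylidene)propane-1,3-diol | OCC(=C(C)C)CO | intermediate
3 | 2-(TBSO-methyl)-3-methylbut-2-en-1-ol | OCC(=C(C)C)CO[Si](C)(C)C(C)(C)C | intermediate
4 | {[2-(bromomethyl)-3-methylbut-2-en-1-yl]oxy}(tert-butyl)dimethylsilane | BrCC(=C(C)C)CO[Si](C)(C)C(C)(C)C | intermediate
5 | 2-methylprop-2-en-1-ol | C=C(C)CO | starting material
6 | dilithiated 2-methylprop-2-en-1-ol (C,O-dianion) | [Li]CC(=C)CO[Li] | intermediate (not isolated)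
7 | 5-(TBSO-methyl)-6-methyl-2-methylidenehept-5-en-1-ol | C=C(CO)CCC(=C(C)C)CO[Si](C)(C)C(C)(C)C | intermediate
8 | {(2R)-2-[3-(TBSO-methyl)-4-methylpent-3-en-1-yl]oxiran-2-yl}methanol | OC[C@]1(CCC(=C(C)C)CO[Si](C)(C)C(C)(C)C)CO1 | intermediate
9 | (2R)-5-(TBSO-methyl)-2,6-dimethylhept-5-ene-1,2-diol | C[C@](O)(CO)CCC(=C(C)C)CO[Si](C)(C)C(C)(C)C | intermediate
10 | primary monotosylate of 9 | C[C@](O)(COS(=O)(=O)c1ccc(C)cc1)CCC(=C(C)C)CO[Si](C)(C)C(C)(C)C | intermediate (not isolated)
11 | (2R)-2-[3-(TBSO-methyl)-4-methylpent-3-en-1-yl]-2-methyloxirane | C[C@@]1(CCC(=C(C)C)CO[Si](C)(C)C(C)(C)C)CO1 | intermediate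
12 | methyl 4-oxobutanoate | COC(=O)CCC=O | starting material
13 | methyl (4R)-4-hydroxyhept-6-ynoate | C#CC[C@H](O)CCC(=O)OC | intermediate (not isolated)
14 | (5R)-5-(prop-2-yn-1-yl)oxolan-2-one | C#CC[C@H]1CCC(=O)O1 | intermediate
15 | E-alkenyl(dimethyl)alane from 14 | C[Al](C)/C=C(C)/C[C@H]1CCC(=O)O1 | intermediate (not isolated)
16 | (5R)-5-[(2E)-3-iodo-2-methylprop-2-en-1-yl]oxolan-2-one | I/C=C(C)/C[C@H]1CCC(=O)O1 | intermediate
17 | (3S,5R)-5-[(2E)-3-iodo-2-methylprop-2-en-1-yl]-3-methyloxolan-2-one | I/C=C(C)/C[C@H]1C[C@H](C)C(=O)O1 | intermediate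
18 | (3S,5R)-5-[(2E)-3-iodo-2-methylprop-2-en-1-yl]-3-methyloxolan-2-ol (anomers) | I/C=C(C)/C[C@H]1C[C@H](C)C(O)O1 | intermediate
19 | (3S,5R,7E)-8-iodo-3,7-dimethyloct-7-en-1-yn-5-ol | C#C[C@@H](C)C[C@@H](O)C/C(C)=C/I | intermediate
20 | tert-butyl{[(3S,5R,7E)-8-iodo-3,7-dimethyloct-7-en-1-yn-5-yl]oxy}dimethylsilane | C#C[C@@H](C)C[C@@H](O[Si](C)(C)C(C)(C)C)C/C(C)=C/I | intermediate
21 | lithium acetylide of 20 | [Li]C#C[C@@H](C)C[C@@H](O[Si](C)(C)C(C)(C)C)C/C(C)=C/I | intermediate (not isolated)
22 | (6R,10S,12R,14E)-15-iodo-2,6,10,14-tetramethyl-12-(TBSO)-3-(TBSO-methyl)pentadeca-2,14-dien-8-yn-6-ol | C[C@@](O)(CCC(=C(C)C)CO[Si](C)(C)C(C)(C)C)CC#C[C@@H](C)C[C@@H](O[Si](C)(C)C(C)(C)C)C/C(C)=C/I | intermediate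
23 | acetate of 22 | CC(=O)O[C@](C)(CCC(=C(C)C)CO[Si](C)(C)C(C)(C)C)CC#C[C@@H](C)C[C@@H](O[Si](C)(C)C(C)(C)C)C/C(C)=C/I | intermediate
24 | (6R,10S,12R,14E)-12-hydroxy-3-(hydroxymethyl)-15-iodo-2,6,10,14-tetramethylpentadeca-2,14-dien-8-yn-6-yl acetate | CC(=O)O[C@](C)(CCC(=C(C)C)CO)CC#C[C@@H](C)C[C@@H](O)C/C(C)=C/I | intermediate
25 | (6R,10S,12R,14E)-3-formyl-12-hydroxy-15-iodo-2,6,10,14-tetramethylpentadeca-2,14-dien-8-yn-6-yl acetate | CC(=O)O[C@](C)(CCC(=C(C)C)C=O)CC#C[C@@H](C)C[C@@H](O)C/C(C)=C/I | intermediate
26 | (3R)-6-formyl-1-{(2Z,3S,5R)-5-[(2E)-3-iodo-2-methylprop-2-en-1-yl]-3-methyloxolan-2-ylidene}-3,7-dimethyloct-6-en-3-yl acetate | CC(=O)O[C@](C)(CCC(=C(C)C)C=O)C/C=C1\O[C@H](C[C@@H]1C)C/C(C)=C/I | intermediate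
27 | (4R,6Z,8S,10R,12E)-14-hydroxy-7,10-epoxycembra-1(15),6,12-trien-4-yl acetate (C14 epimers) | CC(=O)O[C@@]1(C)C/C=C2\O[C@H](C[C@@H]2C)C/C(C)=C/C(O)C(=C(C)C)CC1 | intermediate
28 | (4R,6Z,8S,10R,12E)-14-oxo-7,10-epoxycembra-1(15),6,12-trien-4-yl acetate (precursor of the key step) | CC(=O)O[C@@]1(C)C/C=C2\O[C@H](C[C@@H]2C)C/C(C)=C/C(=O)C(=C(C)C)CC1 | intermediate
29 | (4R,6Z,8S,10R,12S,13R)-7,10:12,13-diepoxy-14-oxocembra-1(15),6-dien-4-yl acetate | CC(=O)O[C@@]1(C)C/C=C2\O[C@H](C[C@@H]2C)C[C@]2(C)O[C@H]2C(=O)C(=C(C)C)CC1 | target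

Total step count: 21.
Longest linear sequence: 15 steps (steps 1–7, then 14–21); the other branch is steps 8–13, then 14–21 (14 steps).

Steps most likely to fail

Step 21. The peroxide anion may attack both faces of C12=C13, or the wrong one, if the macrocycle does not hold one conformation. The fallback sets out from carbinol 27 and uses reagent control on the allylic alcohol. Sharpless epoxidation (Ti(OiPr)4, L-(+)-diisopropyl tartrate, t-BuOOH, 4 Å MS, CH2Cl2, −20 °C) should epoxidise C12=C13 of the C14 epimer that is matched to the tartrate, on the face the reagent dictates, to give the macrocyclic epoxy alcohol F1. The slow-reacting epimer is returned to the pool by oxidation to 28 and Luche reduction. Dess–Martin oxidation of F1 (pyridine buffer) then gives 29, so the fallback comes back at the target.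

Step 19. Ring closure may lose out to oligomerisation, or the alkenylchromium may add too slowly to the hindered aldehyde once the chain is stiffened by the oxolane. The enol ether may also be eroded by the chromium(III) salts. The fallback sets out from ynol aldehyde 25 and changes the order of ring formation. The Nozaki–Hiyama–Kishi closure is run on the more flexible open chain to give the macrocyclic ynediol F2. Manganese dioxide oxidises only its allylic C14 alcohol to give the macrocyclic ynone F3. Gold(I)-catalysed transannular 5-exo-dig hydroalkoxylation by the C10 hydroxyl then closes the oxolane and returns to the route at 28.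

Step 14. Iodine–lithium exchange at C13 may compete with alkyne deprotonation, and BF3 may rearrange the 2,2-disubstituted epoxide or ionise the allylic silyl ether before the acetylide arrives. The fallback sets out from diol 9 and uses an electrophile that needs neither a Lewis acid nor an alkyllithium. The diol is converted with 1,1′-sulfonyldiimidazole and NaH (THF) into the cyclic sulfate F4. The acetylide of 20, generated with LDA, opens F4 at the CH2 carbon to give the lithium alkyl sulfate F5. Brief hydrolysis (catalytic H2SO4, one equivalent of water, THF) gives 22, where the route is rejoined.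

Further compounds
F1 | step 21 | (4R,6Z,8S,10R,12S,13S)-7,10:12,13-diepoxy-14-hydroxycembra-1(15),6-dien-4-yl acetate (C14 as in the matched epimer of 27, not assigned) | CC(=O)O[C@@]1(C)C/C=C2\O[C@H](C[C@@H]2C)C[C@]2(C)O[C@H]2C(O)C(=C(C)C)CC1
F2 | step 19 | (4R,8S,10R,12E)-10,14-dihydroxycembra-1(15),12-dien-6-yn-4-yl acetate (C14 epimers) | CC(=O)O[C@@]1(C)CC#C[C@@H](C)C[C@@H](O)C/C(C)=C/C(O)C(=C(C)C)CC1
F3 | step 19 | (4R,8S,10R,12E)-10-hydroxy-14-oxocembra-1(15),12-dien-6-yn-4-yl acetate | CC(=O)O[C@@]1(C)CC#C[C@@H](C)C[C@@H](O)C/C(C)=C/C(=O)C(=C(C)C)CC1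
F4 | step 14 | (4R)-4-methyl-4-[3-(TBSO-methyl)-4-methylpent-3-en-1-yl]-1,3,2-dioxathiolane 2,2-dioxide | C[C@@]1(CCC(=C(C)C)CO[Si](C)(C)C(C)(C)C)COS(=O)(=O)O1
F5 | step 14 | lithium (6R,10S,12R,14E)-15-iodo-2,6,10,14-tetramethyl-12-(TBSO)-3-(TBSO-methyl)pentadeca-2,14-dien-8-yn-6-yl sulfate | C[C@@](OS(=O)(=O)[O-])(CCC(=C(C)C)CO[Si](C)(C)C(C)(C)C)CC#C[C@@H](C)C[C@@H](O[Si](C)(C)C(C)(C)C)C/C(C)=C/I.[Li+]
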